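**Retrosynthetic overview**
- Target ⇒ intermolecular endo [4+2] cycloaddition, catalysed by a Diels–Alderase, between a dienyl chalcone (diene) and a 3,5-dihydroxy-4-prenyl chalcone (dienophile). The cyclohexene is the only ring built and is formed last, with all three stereocentres set in that step.
- Dienyl chalcone ⇒ Suzuki coupling of an iodo-chalcone tetraacetate with an (E)-dienyl boronate; the iodo-chalcone ⇒ Claisen–Schmidt condensation of 3-iodo-2,4-dihydroxyacetophenone with MOM-protected 2,4-dihydroxybenzaldehyde.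
- Dienophile chalcone ⇒ Claisen–Schmidt condensation of the same aldehyde with 3,5-bis(MOM-oxy)-4-prenylacetophenone, made by directed ortho-lithiation/prenylation of ketal-masked 3,5-dihydroxyacetophenone.
- Ring order: all four benzene rings are bought; a temporary dioxolane is made and removed; the cyclohexene comes last.

Assumption: the SMILES is taken as the authoritative structure, so the aroyl ring is 3,5-dihydroxy-4-prenylphenyl (no hydroxyl ortho to the ketone) and the cyclohexene is (1S,5S,6R), the cis,trans (endo) series.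

**Route**

Step 1
Reactants: 1 2,4-dihydroxybenzaldehyde
Product: 2 2,4-bis(methoxymethoxy)benzaldehyde
Conditions: NaH (2.5 equiv), MOMCl (2.5 equiv), DMF, 0 °C → rt
Reagents that add atoms: chloromethyl methyl ether (MOMCl), COCCl
Why: Williamson O-alkylation of both sodium phenoxides (the chelated ortho-OH included) gives base-stable acetal protection for the later Claisen–Schmidt steps.

Step 2
Reactants: 3 1-(2,4-dihydroxyphenyl)ethanone
Product: 4 1-(2,4-dihydroxy-3-iodophenyl)ethanone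
Conditions: I2 (0.4 equiv), HIO3 (0.2 equiv), EtOH/H2O, 35 °C
Reagents that add atoms: iodine, II; iodic acid, O[I](=O)=O
Why: electrophilic aromatic iodination goes to C3, the position ortho to both hydroxyls of the chelated resacetophenone, and iodic acid reoxidises iodide so that all iodine is used.

Step 3
Reactants: 4 1-(2,4-dihydroxy-3-iodophenyl)ethanone
Product: 5 1-[2-hydroxy-3-iodo-4-(methoxymethoxy)phenyl]ethanone
Conditions: MOMCl (1.1 equiv), K2CO3 (1.5 equiv), acetone, 0 °C → rt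
Reagents that add atoms: chloromethyl methyl ether (MOMCl), COCCl
Why: selective Williamson etherification of the non-chelated, more acidic 4-OH, because the 2-OH stays hydrogen-bonded to the ketone.

Step 4
Reactants: 5 1-[2-hydroxy-3-iodo-4-(methoxymethoxy)phenyl]ethanone; 2 2,4-bis(methoxymethoxy)benzaldehyde
Product: 6 (E)-3-[2,4-bis(methoxymethoxy)phenyl]-1-[2-hydroxy-3-iodo-4-(methoxymethoxy)phenyl]prop-2-en-1-one
Conditions: KOH (10 equiv), EtOH/H2O, rt, 36 h; then dilute HCl to pH 5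
Reagents that add atoms: none
Why: Claisen–Schmidt (crossed aldol) condensation of the only enolisable ketone with a non-enolisable aldehyde gives the conjugated E-enone under thermodynamic control, and the aryl iodide and MOM acetals are inert to hydroxide.

Step 5
Reactants: 6 (E)-3-[2,4-bis(methoxymethoxy)phenyl]-1-[2-hydroxy-3-iodo-4-(methoxymethoxy)phenyl]prop-2-en-1-one
Product: 7 (E)-1-(2,4-dihydroxy-3-iodophenyl)-3-(2,4-dihydroxyphenyl)prop-2-en-1-one
Conditions: 3 N aq. HCl, MeOH/THF, 50 °C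
Reagents that add atoms: none
Why: acid-catalysed acetal methanolysis removes the three MOM groups while the molecule still carries no acid-sensitive diene or prenyl group.

Step 6
Reactants: 7 (E)-1-(2,4-dihydroxy-3-iodophenyl)-3-(2,4-dihydroxyphenyl)prop-2-en-1-one
Product: 8 (E)-1-(2,4-diacetoxy-3-iodophenyl)-3-(2,4-diacetoxyphenyl)prop-2-en-1-one
Conditions: Ac2O (8 equiv), pyridine, DMAP (cat.), CH2Cl2, 0 °C → rt
Reagents that add atoms: acetic anhydride, CC(=O)OC(C)=O
Why: DMAP-catalysed O-acylation of all four phenols gives a phenol-free aryl iodide that tolerates palladium coupling and whose protecting groups can later be removed without acid.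

Step 7
Reactants: 9 2-methylbut-1-en-3-yne
Product: 10 4,4,5,5-tetramethyl-2-[(1E)-3-methylbuta-1,3-dien-1-yl]-1,3,2-dioxaborolane
Conditions: HBpin (1.05 equiv), Cp2Zr(H)Cl (5 mol%), Et3N (10 mol%), neat, 60 °C
Reagents that add atoms: pinacolborane, CC1(C)OBOC1(C)C
Why: zirconocene hydride-catalysed syn-hydroboration of the terminal alkyne is anti-Markovnikov and E-selective and leaves the 1,1-disubstituted alkene untouched.

Step 8
Reactants: 8 (E)-1-(2,4-diacetoxy-3-iodophenyl)-3-(2,4-diacetoxyphenyl)prop-2-en-1-one; 10 4,4,5,5-tetramethyl-2-[(1E)-3-methylbuta-1,3-dien-1-yl]-1,3,2-dioxaborolane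
Product: 11 (E)-1-{2,4-diacetoxy-3-[(1E)-3-methylbuta-1,3-dien-1-yl]phenyl}-3-(2,4-diacetoxyphenyl)prop-2-en-1-one
Conditions: PdCl2(dppf) (5 mol%), anhydrous K3PO4 (2.5 equiv), 1,4-dioxane, 70 °C, BHT (cat.), dark
Reagents that add atoms: none
Why: Suzuki–Miyaura cross-coupling (oxidative addition of the carbon–iodine bond to zerovalent palladium, transmetallation, reductive elimination) transfers the dienyl group with retention of E geometry, and the acetates stop the flanking phenols from cyclising onto the new diene at 70 °C.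

Step 9
Reactants: 11 (E)-1-{2,4-diacetoxy-3-[(1E)-3-methylbuta-1,3-dien-1-yl]phenyl}-3-(2,4-diacetoxyphenyl)prop-2-en-1-one
Product: 12 (E)-1-{2,4-dihydroxy-3-[(1E)-3-methylbuta-1,3-dien-1-yl]phenyl}-3-(2,4-dihydroxyphenyl)prop-2-en-1-one
Conditions: K2CO3 (0.5 equiv), MeOH/THF, 0 °C, argon, 30 min; pH 6 phosphate buffer; run immediately before step 16
Reagents that add atoms: none
Why: base-catalysed transesterification (methanolysis) of the four aryl acetates is fast at 0 °C and avoids the acid or heat that would isomerise the ortho-hydroxy dienylarene to a 2,2-dimethylchromene.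

Step 10
Reactants: 13 1-(3,5-dihydroxyphenyl)ethanone
Product: 14 1-[3,5-bis(methoxymethoxy)phenyl]ethanone
Conditions: MOMCl (2.6 equiv), K2CO3 (4 equiv), acetone, 0 °C → rt
Reagents that add atoms: chloromethyl methyl ether (MOMCl), COCCl
Why: Williamson etherification of the two unhindered phenols installs MOM groups that later direct ortho-lithiation.

Step 11
Reactants: 14 1-[3,5-bis(methoxymethoxy)phenyl]ethanone
Product: 15 2-[3,5-bis(methoxymethoxy)phenyl]-2-methyl-1,3-dioxolane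
Conditions: (TMSOCH2)2 (1.5 equiv), TMSOTf (5 mol%), CH2Cl2, −78 → −20 °C; pyridine quench
Reagents that add atoms: 1,2-bis(trimethylsilyloxy)ethane, C[Si](C)(C)OCCO[Si](C)(C)C
Why: Noyori ketalisation masks the ketone as an achiral dioxolane under aprotic conditions that spare the aryl MOM acetals, driven by formation of hexamethyldisiloxane.

Step 12
Reactants: 15 2-[3,5-bis(methoxymethoxy)phenyl]-2-methyl-1,3-dioxolane
Product: 17 2-[3,5-bis(methoxymethoxy)-4-(3-methylbut-2-en-1-yl)phenyl]-2-methyl-1,3-dioxolane, via aryllithium 16 (not isolated)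
Conditions: n-BuLi (1.2 equiv), THF, 0 °C, 1 h; CuI (10 mol%), prenyl bromide (1.5 equiv), −78 °C → rt
Reagents that add atoms: 1-bromo-3-methylbut-2-ene (prenyl bromide), CC(C)=CCBr
Why: directed ortho-metalation occurs at C4, the only position flanked by two chelating MOM ethers, and copper-catalysed SN2 alkylation of the aryllithium with prenyl bromide gives the linear prenyl group.

Step 13
Reactants: 17 2-[3,5-bis(methoxymethoxy)-4-(3-methylbut-2-en-1-yl)phenyl]-2-methyl-1,3-dioxolane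
Product: 18 1-[3,5-bis(methoxymethoxy)-4-(3-methylbut-2-en-1-yl)phenyl]ethanone
Conditions: PPTS (0.2 equiv), acetone/H2O (10:1), 40 °C
Reagents that add atoms: water, O
Why: mild acid-catalysed ketal hydrolysis frees the aryl methyl ketone at an acidity too low to cleave aryl MOM ethers or protonate the prenyl alkene.

Step 14
Reactants: 18 1-[3,5-bis(methoxymethoxy)-4-(3-methylbut-2-en-1-yl)phenyl]ethanone; 2 2,4-bis(methoxymethoxy)benzaldehyde
Product: 19 (E)-1-[3,5-bis(methoxymethoxy)-4-(3-methylbut-2-en-1-yl)phenyl]-3-[2,4-bis(methoxymethoxy)phenyl]prop-2-en-1-one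
Conditions: KOH (10 equiv), EtOH/H2O, rt, 24 h
Reagents that add atoms: none
Why: Claisen–Schmidt condensation of the methyl ketone with the non-enolisable aldehyde gives the E-chalcone, with the prenyl group and MOM acetals stable to base.

Step 15
Reactants: 19 (E)-1-[3,5-bis(methoxymethoxy)-4-(3-methylbut-2-en-1-yl)phenyl]-3-[2,4-bis(methoxymethoxy)phenyl]prop-2-en-1-one
Product: 20 (E)-1-[3,5-dihydroxy-4-(3-methylbut-2-en-1-yl)phenyl]-3-(2,4-dihydroxyphenyl)prop-2-en-1-one
Conditions: 3 N aq. HCl/MeOH (1:5), rt → 40 °C, argon, stopped at full conversion; NaHCO3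
Reagents that add atoms: none
Why: acid-catalysed acetal methanolysis removes the four MOM groups, and is kept mild and short so the prenyl group does not close onto a flanking phenol to give a chroman.

Step 16
Reactants: 20 (E)-1-[3,5-dihydroxy-4-(3-methylbut-2-en-1-yl)phenyl]-3-(2,4-dihydroxyphenyl)prop-2-en-1-one; 12 (E)-1-{2,4-dihydroxy-3-[(1E)-3-methylbuta-1,3-dien-1-yl]phenyl}-3-(2,4-dihydroxyphenyl)prop-2-en-1-one
Product: 21 (E)-1-{3-[(1S,5S,6R)-6-[3,5-dihydroxy-4-(3-methylbut-2-en-1-yl)benzoyl]-5-(2,4-dihydroxyphenyl)-3-methylcyclohex-2-en-1-yl]-2,4-dihydroxyphenyl}-3-(2,4-dihydroxyphenyl)prop-2-en-1-one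
Conditions: 20 (3 equiv), 12 (1 equiv, added in portions), recombinant MaDA (Morus alba Diels–Alderase, an FAD-dependent intermolecular Diels–Alderase of the pericyclase class, endo-selective isoform), 50 mM Tris-HCl pH 8.0, DMSO (5 vol%), 37 °C, dark
Reagents that add atoms: none
Why: the Diels–Alderase holds the s-cis diene of 12 over the enone of 20 in one endo orientation, so this enzyme-catalysed intermolecular Diels–Alder reaction sets all three stereocentres at once from two achiral chalcones (aroyl cis to the C1 aryl, trans to the C5 aryl) as the single (1S,5S,6R) enantiomer.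

**Compound list**

1 | 2,4-dihydroxybenzaldehyde | O=Cc1ccc(O)cc1O | starting material
2 | 2,4-bis(methoxymethoxy)benzaldehyde | COCOc1ccc(C=O)c(OCOC)c1 | intermediate
3 | 1-(2,4-dihydroxyphenyl)ethanone | CC(=O)c1ccc(O)cc1O | starting material
4 | 1-(2,4-dihydroxy-3-iodophenyl)ethanone | CC(=O)c1ccc(O)c(I)c1O | intermediate
5 | 1-[2-hydroxy-3-iodo-4-(methoxymethoxy)phenyl]ethanone | CC(=O)c1ccc(OCOC)c(I)c1O | intermediate
6 | (E)-3-[2,4-bis(methoxymethoxy)phenyl]-1-[2-hydroxy-3-iodo-4-(methoxymethoxy)phenyl]prop-2-en-1-one | COCOc1ccc(/C=C/C(=O)c2ccc(OCOC)c(I)c2O)c(OCOC)c1 | intermediate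
7 | (E)-1-(2,4-dihydroxy-3-iodophenyl)-3-(2,4-dihydroxyphenyl)prop-2-en-1-one | O=C(/C=C/c1ccc(O)cc1O)c1ccc(O)c(I)c1O | intermediate
8 | (E)-1-(2,4-diacetoxy-3-iodophenyl)-3-(2,4-diacetoxyphenyl)prop-2-en-1-one | CC(=O)Oc1ccc(/C=C/C(=O)c2ccc(OC(C)=O)c(I)c2OC(C)=O)c(OC(C)=O)c1 | intermediate
9 | 2-methylbut-1-en-3-yne | C=C(C)C#C | starting material
10 | 4,4,5,5-tetramethyl-2-[(1E)-3-methylbuta-1,3-dien-1-yl]-1,3,2-dioxaborolane | CC(=C)/C=C/B1OC(C)(C)C(C)(C)O1 | intermediate
11 | (E)-1-{2,4-diacetoxy-3-[(1E)-3-methylbuta-1,3-dien-1-yl]phenyl}-3-(2,4-diacetoxyphenyl)prop-2-en-1-one | CC(=C)/C=C/c1c(OC(C)=O)ccc(C(=O)/C=C/c2ccc(OC(C)=O)cc2OC(C)=O)c1OC(C)=O | intermediate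
12 | (E)-1-{2,4-dihydroxy-3-[(1E)-3-methylbuta-1,3-dien-1-yl]phenyl}-3-(2,4-dihydroxyphenyl)prop-2-en-1-one | CC(=C)/C=C/c1c(O)ccc(C(=O)/C=C/c2ccc(O)cc2O)c1O | intermediate
13 | 1-(3,5-dihydroxyphenyl)ethanone | CC(=O)c1cc(O)cc(O)c1 | starting material
14 | 1-[3,5-bis(methoxymethoxy)phenyl]ethanone | CC(=O)c1cc(OCOC)cc(OCOC)c1 | intermediate
15 | 2-[3,5-bis(methoxymethoxy)phenyl]-2-methyl-1,3-dioxolane | CC1(c2cc(OCOC)cc(OCOC)c2)OCCO1 | intermediate
16 | [2,6-bis(methoxymethoxy)-4-(2-methyl-1,3-dioxolan-2-yl)phenyl]lithium | CC1(c2cc(OCOC)c([Li])c(OCOC)c2)OCCO1 | intermediate (not isolated)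
17 | 2-[3,5-bis(methoxymethoxy)-4-(3-methylbut-2-en-1-yl)phenyl]-2-methyl-1,3-dioxolane | CC(C)=CCc1c(OCOC)cc(C2(C)OCCO2)cc1OCOC | intermediate
18 | 1-[3,5-bis(methoxymethoxy)-4-(3-methylbut-2-en-1-yl)phenyl]ethanone | CC(C)=CCc1c(OCOC)cc(C(C)=O)cc1OCOC | intermediate
19 | (E)-1-[3,5-bis(methoxymethoxy)-4-(3-methylbut-2-en-1-yl)phenyl]-3-[2,4-bis(methoxymethoxy)phenyl]prop-2-en-1-one | CC(C)=CCc1c(OCOC)cc(C(=O)/C=C/c2ccc(OCOC)cc2OCOC)cc1OCOC | intermediate
20 | (E)-1-[3,5-dihydroxy-4-(3-methylbut-2-en-1-yl)phenyl]-3-(2,4-dihydroxyphenyl)prop-2-en-1-one | CC(C)=CCc1c(O)cc(C(=O)/C=C/c2ccc(O)cc2O)cc1O | intermediate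
21 | (E)-1-{3-[(1S,5S,6R)-6-[3,5-dihydroxy-4-(3-methylbut-2-en-1-yl)benzoyl]-5-(2,4-dihydroxyphenyl)-3-methylcyclohex-2-en-1-yl]-2,4-dihydroxyphenyl}-3-(2,4-dihydroxyphenyl)prop-2-en-1-one | CC(C)=CCc1c(O)cc(C(=O)[C@H]2[C@@H](c3c(O)ccc(C(=O)/C=C/c4ccc(O)cc4O)c3O)C=C(C)C[C@@H]2c2ccc(O)cc2O)cc1O | target

**Step count and risks**

Total steps: 16. Longest linear sequence: 8 steps (3 → 4 → 5 → 6 → 7 → 8 → 11 → 12 → 21; steps 2, 3, 4, 5, 6, 8, 9 and 16).

Most likely to fail, first: step 16. The aroyl ring of 20 has no hydroxyl ortho to the ketone, unlike the enzyme's native morachalcone dienophile, so acceptance of 20 is untested. In addition, 12 carries its own 2'-hydroxychalcone and can compete as a dienophile; this is why 20 is used in excess and 12 is added in portions. The fallback sets out from 20 and 11 and comes back to the route at 21. Compound 20 is peracetylated (Ac2O, pyridine, DMAP, CH2Cl2) to (E)-1-[3,5-diacetoxy-4-(3-methylbut-2-en-1-yl)phenyl]-3-(2,4-diacetoxyphenyl)prop-2-en-1-one F1. F1 and 11 are heated (toluene, 150 °C, sealed tube, BHT) in an uncatalysed thermal Diels–Alder reaction, and the endo adduct is separated from the exo isomer on silica as the racemic endo octaacetate F2. Preparative HPLC on a chiral stationary phase (amylose tris(3,5-dimethylphenylcarbamate)) gives the (1S,5S,6R) octaacetate F3, assigned by circular dichroism. K2CO3 in MeOH at 0 °C then removes the eight acetates to give 21.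

Second: step 15. The prenyl group sits between two phenols once the MOM groups fall off and can cyclise to a 2,2-dimethylchroman under acid. The fallback sets out from 15 and comes back at 20. Compound 15 is lithiated as in step 12 (to 16) and quenched with allyl bromide (CuI cat.) to give the allyl dioxolane F4. PPTS in acetone/H2O gives the allyl ketone F5, and Claisen–Schmidt condensation with 2 (KOH, EtOH/H2O) gives the allyl tetra-MOM chalcone F6. HCl/MeOH then gives the allyl tetrahydroxychalcone F7; the allyl group cannot form a stabilised tertiary cation, so no chroman forms. Finally, olefin cross-metathesis with 2-methylbut-2-ene (second-generation Hoveyda–Grubbs catalyst, CH2Cl2, 40 °C) turns the allyl group into prenyl and gives 20.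

Third: step 8. The iodide is flanked by two acetoxy groups, the dienyl boronate can protodeboronate, and phosphate may strip acetates. The fallback sets out from 8 and comes back at 11. A Mizoroki–Heck reaction of 8 with 2-methylbut-3-en-2-ol (Pd(OAc)2, n-Bu4NCl, NaHCO3, DMF, 70 °C) gives the tertiary allylic alcohol (E)-1-{2,4-diacetoxy-3-[(1E)-3-hydroxy-3-methylbut-1-en-1-yl]phenyl}-3-(2,4-diacetoxyphenyl)prop-2-en-1-one F8. Its dehydration with Burgess reagent (toluene, 60 °C) can only eliminate towards a methyl group and gives the diene 11.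

**Further compounds**

F1 | step 16 | (E)-1-[3,5-diacetoxy-4-(3-methylbut-2-en-1-yl)phenyl]-3-(2,4-diacetoxyphenyl)prop-2-en-1-one | CC(C)=CCc1c(OC(C)=O)cc(C(=O)/C=C/c2ccc(OC(C)=O)cc2OC(C)=O)cc1OC(C)=O
F2 | step 16 | racemic endo octaacetate of 21 (1:1 mixture of the 1S,5S,6R and 1R,5R,6S enantiomers) | CC(C)=CCc1c(OC(C)=O)cc(C(=O)[C@H]2[C@@H](c3c(OC(C)=O)ccc(C(=O)/C=C/c4ccc(OC(C)=O)cc4OC(C)=O)c3OC(C)=O)C=C(C)C[C@@H]2c2ccc(OC(C)=O)cc2OC(C)=O)cc1OC(C)=O.CC(C)=CCc1c(OC(C)=O)cc(C(=O)[C@@H]2[C@H](c3c(OC(C)=O)ccc(C(=O)/C=C/c4ccc(OC(C)=O)cc4OC(C)=O)c3OC(C)=O)C=C(C)C[C@H]2c2ccc(OC(C)=O)cc2OC(C)=O)cc1OC(C)=O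
F3 | step 16 | (1S,5S,6R) octaacetate of 21 | CC(C)=CCc1c(OC(C)=O)cc(C(=O)[C@H]2[C@@H](c3c(OC(C)=O)ccc(C(=O)/C=C/c4ccc(OC(C)=O)cc4OC(C)=O)c3OC(C)=O)C=C(C)C[C@@H]2c2ccc(OC(C)=O)cc2OC(C)=O)cc1OC(C)=O
F4 | step 15 | 2-[3,5-bis(methoxymethoxy)-4-(prop-2-en-1-yl)phenyl]-2-methyl-1,3-dioxolane | C=CCc1c(OCOC)cc(C2(C)OCCO2)cc1OCOC
F5 | step 15 | 1-[3,5-bis(methoxymethoxy)-4-(prop-2-en-1-yl)phenyl]ethanone | C=CCc1c(OCOC)cc(C(C)=O)cc1OCOC
F6 | step 15 | (E)-1-[3,5-bis(methoxymethoxy)-4-(prop-2-en-1-yl)phenyl]-3-[2,4-bis(methoxymethoxy)phenyl]prop-2-en-1-one | C=CCc1c(OCOC)cc(C(=O)/C=C/c2ccc(OCOC)cc2OCOC)cc1OCOC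
F7 | step 15 | (E)-1-[3,5-dihydroxy-4-(prop-2-en-1-yl)phenyl]-3-(2,4-dihydroxyphenyl)prop-2-en-1-one | C=CCc1c(O)cc(C(=O)/C=C/c2ccc(O)cc2O)cc1O
F8 | step 8 | (E)-1-{2,4-diacetoxy-3-[(1E)-3-hydroxy-3-methylbut-1-en-1-yl]phenyl}-3-(2,4-diacetoxyphenyl)prop-2-en-1-one | CC(C)(O)/C=C/c1c(OC(C)=O)ccc(C(=O)/C=C/c2ccc(OC(C)=O)cc2OC(C)=O)c1OC(C)=O
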